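**Plan**

1. Cuts, in retrosynthetic order: the C3–O ester bond (acid from tiglic acid); then the C8 oxygen, the C3–O/C4–O bonds and C4–C15, back to a Δ6-octalin with oxygen at C4; then C5–C10 and C8–C9 together; last C4–C5 of the open chain.
2. What makes the double cut possible: ring B holds its only alkene at C6=C7, between C5 and C8, with C11 already on C7. Read backwards, C5=C6–C7=C8 is a diene and C9=C10 a dienophile once the angular C14 is carried as a formyl group on C10; the four carbons C1–C4 tie the two together.
3. Forward: ε-caprolactone gives C14, C10 and C1–C4; an enyne from 2-methylbut-3-yn-2-ol gives C5–C8 and C11–C13. The chain is joined at C4–C5, then rings A and B close in one step (step 10). After that C14 becomes methyl, C8 is oxygenated, ring A becomes the 4-methyl-Δ3 alkene and is dihydroxylated, the ester is attached and C8 is oxidised.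
4. The diene carries no oxygen at C8, so its nucleophilic end (C8) and the electrophilic CH2 (C9) of the Lewis-acid-bound 2-methylene aldehyde are the pair the tether brings together, and nothing in the substrate is labile to the Lewis acid; the C8 oxygen is added later with SeO2.
5. Stereochemistry: the C4 carbinol centre (Noyori transfer hydrogenation) steers the diene face and so fixes C5 and C10; their trans relation comes from the formyl-endo/tether-exo arrangement. C4 is then oxidised, C3/C4 are set by osmylation anti to C14, and C2′/C3′ come from a Sharpless epoxidation and an inverting chloride opening.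

Key step: step 10

Remark: eudesmane numbering (C1–C15; C11 on C7, C14 on C10, C15 on C4) is used for the bicyclic compounds and for the chain atoms that become them; β is the face of C14. The C8 alcohol of 17–34 is drawn α; its configuration is of no consequence because C8 ends as the ketone.

**Route**

Step 1
Reactants: 1 2-methylbut-3-yn-2-ol (two molecules)
Product: 2 2,6-dimethyl-3-methylidenehept-4-yne-2,6-diol
Conditions: Pd(OAc)2 (2 mol %), tris(2,6-dimethoxyphenyl)phosphine (2 mol %), toluene, rt
Reagents that add atoms: none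
Why: Pd-catalysed head-to-tail dimerisation of a terminal alkyne (hydroalkynylation), known for tertiary propargylic alcohols, adds the C–H of one alkyne across the other and so places a carbinol on the 1,1-disubstituted alkene carbon (later C7 with C11).

Step 2
Reactants: 2 2,6-dimethyl-3-methylidenehept-4-yne-2,6-diol
Product: 3 2-methyl-3-methylidenepent-4-yn-2-ol
Conditions: NaH (5 mol %), toluene, 110 °C, acetone distilled off
Reagents that add atoms: none
Why: Retro-Favorskii cleavage; only the propargylic alkoxide can expel an acetylide, so acetone is lost from the alkyne end and the allylic tertiary alcohol stays.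

Step 3
Reactants: 4 oxepan-2-one (ε-caprolactone)
Product: 5 6-hydroxy-N-methoxy-N-methylhexanamide
Conditions: MeNHOMe·HCl, i-PrMgCl (3 equiv), THF, −20 → 0 °C
Reagents that add atoms: N,O-dimethylhydroxylamine hydrochloride, CNOC.Cl
Why: Ring opening of the lactone by the magnesium amide (Weinreb amide formation) gives the acyl donor for C4 and frees the primary alcohol that becomes C14.

Step 4
Reactants: 3 2-methyl-3-methylidenepent-4-yn-2-ol; 5 6-hydroxy-N-methoxy-N-methylhexanamide
Product: 7 1,10-dihydroxy-10-methyl-9-methylideneundec-7-yn-6-one, via dilithiated enyne 6 (not isolated)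
Conditions: 3, n-BuLi (2.0 equiv), THF, −78 °C; then 5 (pre-treated with i-PrMgCl, 1.0 equiv), −78 → 0 °C; cold aq. NH4Cl
Reagents that add atoms: none
Why: Acylation of an acetylide by a Weinreb amide; the chelated tetrahedral adduct survives until work-up, so the C4–C5 bond forms without over-addition.

Step 5
Reactants: 7 1,10-dihydroxy-10-methyl-9-methylideneundec-7-yn-6-one
Product: 8 (6R)-10-methyl-9-methylideneundec-7-yne-1,6,10-triol
Conditions: Ru[(R,R)-TsDPEN](p-cymene) (1 mol %), i-PrOH, rt
Reagents that add atoms: none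
Why: Noyori asymmetric transfer hydrogenation of an alkynyl ketone; the alkyne takes the role of the unsaturated group in the organised hydride transfer, so the (R,R)-catalyst should give the (R)-carbinol (C4) and leave the C=C bond alone.

Step 6
Reactants: 8 (6R)-10-methyl-9-methylideneundec-7-yne-1,6,10-triol
Product: 9 (6R,7E)-10-methyl-9-methylideneundec-7-ene-1,6,10-triol
Conditions: Red-Al (5 equiv), THF, 0 °C → rt; aq. Rochelle salt
Reagents that add atoms: none
Why: Alkoxide-directed trans-hydroalumination of the propargylic alcohol and protonolysis give only the (E)-alkene, the standard way from enynols to (E)-dienols, which fixes the C5=C6 geometry of the diene.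

Step 7
Reactants: 9 (6R,7E)-10-methyl-9-methylideneundec-7-ene-1,6,10-triol
Product: 10 (6R,7E)-10-methyl-9-methylidene-1,6,10-tris(triethylsilyloxy)undec-7-ene
Conditions: TESOTf (3.6 equiv), 2,6-lutidine, CH2Cl2, −78 → 0 °C
Reagents that add atoms: triethylsilyl trifluoromethanesulfonate, CC[Si](CC)(CC)OS(=O)(=O)C(F)(F)F
Why: A silyl triflate with a hindered pyridine base silylates primary, secondary and tertiary hydroxyl groups alike and avoids acid, to which the dienyl carbinol would be sensitive.

Step 8
Reactants: 10 (6R,7E)-10-methyl-9-methylidene-1,6,10-tris(triethylsilyloxy)undec-7-ene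
Product: 11 (6R,7E)-10-methyl-9-methylidene-6,10-bis(triethylsilyloxy)undec-7-enal
Conditions: (COCl)2, DMSO, CH2Cl2, −78 → −40 °C; then Et3N, −78 °C → rt
Reagents that add atoms: none
Why: Swern oxidation applied directly to a primary triethylsilyl ether; the chlorosulfonium ion attacks only the least hindered O–Si oxygen and the resulting alkoxysulfonium ion collapses to the aldehyde, while the secondary and tertiary TES ethers are kept.

Step 9
Reactants: 11 (6R,7E)-10-methyl-9-methylidene-6,10-bis(triethylsilyloxy)undec-7-enal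
Product: 13 (6R,7E)-10-methyl-2,9-dimethylidene-6,10-bis(triethylsilyloxy)undec-7-enal, via Mannich base 12 (not isolated)
Conditions: Eschenmoser's salt (2.5 equiv), Et3N, CH2Cl2, rt; used at once
Reagents that add atoms: N,N-dimethylmethylideneammonium iodide (Eschenmoser's salt), C=[N+](C)C.[I-]
Why: Mannich reaction of the aldehyde with the iminium salt and β-elimination of dimethylamine is the standard α-methylenation of aldehydes; it installs C9 under conditions that spare the silyl ethers and the diene.

Step 10
Reactants: 13 (6R,7E)-10-methyl-2,9-dimethylidene-6,10-bis(triethylsilyloxy)undec-7-enal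
Product: 14 (4R,5R,10S)-4α,11-bis(triethylsilyloxy)-15-noreudesm-6-en-14-al (trans-fused, H-5 α, formyl β)
Conditions: Me2AlCl (1.1 equiv), CH2Cl2, −78 → −30 °C
Reagents that add atoms: none
Why: Me2AlCl binds the formyl oxygen and lowers the LUMO of the C9=C10 alkene, and the tethered diene adds in a concerted, asynchronous [4+2] in which the peripheral C8–C9 bond (largest diene HOMO coefficient at C8, largest dienophile LUMO coefficient at C9) runs ahead of the internal C5–C10 bond; the closest known reaction type is the Lewis-acid-promoted type 1 intramolecular Diels–Alder reaction of 1,7,9-decatrienes whose dienophile carries the activating group on the tether carbon. Ring B is closed as the new cyclohexene by the cycloaddition itself, and ring A at the same moment by the four-carbon tether C1–C4 in the fused mode through a chair-like six-membered arrangement. Because the formyl group and the tether sit on the same carbon (C10), the endo preference of the complexed formyl group puts the tether exo, which sets C10 and C5 trans (C14 β, H-5 α). The absolute sense comes from C4: its silyloxy group should take the equatorial site of the chair, anti to the forming C5–C10 bond and away from the axial formyl group, so one diene face is used. Regiochemistry is secured by the tether, which allows only the fused adduct, and here the polarisation of both partners agrees with it; the step depends on the facial and endo selectivities, and minor isomers can be removed here because C4 keeps them diastereomeric.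

Step 11
Reactants: 14 (4R,5R,10S)-4α,11-bis(triethylsilyloxy)-15-noreudesm-6-en-14-al
Product: 16 4α,11-bis(triethylsilyloxy)-15-noreudesm-6-ene (H-5 α, 10β-methyl), via tosylhydrazone 15 (not isolated)
Conditions: TsNHNH2, THF, 4 Å MS, rt; then catecholborane, CHCl3, 0 °C; then NaOAc·3H2O, 60 °C
Reagents that add atoms: none
Why: Caglioti-type reduction of the tosylhydrazone; hydride adds to C=N, acetate triggers loss of sulfinate and N2 from the diazene, and the angular formyl group becomes the C14 methyl under conditions that leave the silyl ethers and the non-conjugated Δ6 alkene untouched.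

Step 12
Reactants: 16 4α,11-bis(triethylsilyloxy)-15-noreudesm-6-ene
Product: 17 4α,11-bis(triethylsilyloxy)-15-noreudesm-6-en-8α-ol
Conditions: SeO2 (0.5 equiv), t-BuOOH (3 equiv, in decane), CH2Cl2, 0 °C → rt
Reagents that add atoms: selenium dioxide, O=[Se]=O; tert-butyl hydroperoxide, CC(C)(C)OO
Why: SeO2 allylic oxidation (ene reaction, then [2,3]-shift of the allylseleninic acid); selenium bonds to the less substituted C6 and hydrogen is taken from the only CH group on the more substituted alkene carbon, the ring CH2 at C8, so the shift returns the C6=C7 alkene with oxygen on C8, on the face away from C14.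

Step 13
Reactants: 17 4α,11-bis(triethylsilyloxy)-15-noreudesm-6-en-8α-ol
Product: 18 8α-(tert-butyldimethylsilyloxy)-4α,11-bis(triethylsilyloxy)-15-noreudesm-6-ene
Conditions: TBSOTf, 2,6-lutidine, CH2Cl2, −78 → 0 °C
Reagents that add atoms: tert-butyldimethylsilyl trifluoromethanesulfonate, CC(C)(C)[Si](C)(C)OS(=O)(=O)C(F)(F)F
Why: Silylation of the hindered allylic alcohol with the silyl triflate gives a TBS ether that will outlast the removal of the C4 TES ether and hinders the Δ6 alkene further.

Step 14
Reactants: 18 8α-(tert-butyldimethylsilyloxy)-4α,11-bis(triethylsilyloxy)-15-noreudesm-6-ene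
Product: 19 8α-(tert-butyldimethylsilyloxy)-11-(triethylsilyloxy)-15-noreudesm-6-en-4α-ol
Conditions: PPTS (0.2 equiv), MeOH/CH2Cl2 1:1, 0 °C
Reagents that add atoms: none
Why: Acid-catalysed methanolysis of silyl ethers follows steric access and silyl size, so the secondary TES ether at C4 should be cleaved while the secondary TBS ether and the tertiary TES ether (about as robust as a secondary TBS ether) remain.

Step 15
Reactants: 19 8α-(tert-butyldimethylsilyloxy)-11-(triethylsilyloxy)-15-noreudesm-6-en-4α-ol
Product: 20 8α-(tert-butyldimethylsilyloxy)-11-(triethylsilyloxy)-15-noreudesm-6-en-4-one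
Conditions: Dess–Martin periodinane, NaHCO3, CH2Cl2, 0 °C → rt; used directly
Reagents that add atoms: none
Why: Buffered Dess–Martin oxidation gives the β,γ-unsaturated ketone without enolisation, so H-5 stays α and the alkene stays at C6=C7; the C4 centre has done its work and is removed here.

Step 16
Reactants: 20 8α-(tert-butyldimethylsilyloxy)-11-(triethylsilyloxy)-15-noreudesm-6-en-4-one
Product: 22 8α-(tert-butyldimethylsilyloxy)-11-(triethylsilyloxy)-15-noreudesma-3,6-dien-4-yl trifluoromethanesulfonate, via lithium enolate 21 (not isolated)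
Conditions: LDA (1.1 equiv), THF, −78 °C; then Comins' reagent, −78 → 0 °C
Reagents that add atoms: N-(5-chloropyridin-2-yl)-1,1,1-trifluoro-N-(trifluoromethylsulfonyl)methanesulfonamide (Comins' reagent), Clc1ccc(nc1)N(S(=O)(=O)C(F)(F)F)S(=O)(=O)C(F)(F)F
Why: Kinetic enol triflate formation; the bulky amide at −78 °C should take the accessible C3 methylene proton in preference to the tertiary H-5 next to the quaternary C10, and O-sulfonylation fixes the alkene at C3=C4.

Step 17
Reactants: 22 8α-(tert-butyldimethylsilyloxy)-11-(triethylsilyloxy)-15-noreudesma-3,6-dien-4-yl trifluoromethanesulfonate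
Product: 23 8α-(tert-butyldimethylsilyloxy)-11-(triethylsilyloxy)eudesma-3,6-diene
Conditions: MeMgBr (2 equiv), Fe(acac)3 (5 mol %), THF/NMP, −30 °C
Reagents that add atoms: methylmagnesium bromide, C[Mg]Br
Why: Iron-catalysed Kumada-type coupling of an alkenyl triflate with a methyl Grignard reagent is fast at low temperature and puts C15 on C4 without moving the alkene.

Step 18
Reactants: 23 8α-(tert-butyldimethylsilyloxy)-11-(triethylsilyloxy)eudesma-3,6-diene
Product: 24 8α-(tert-butyldimethylsilyloxy)-11-(triethylsilyloxy)eudesm-6-ene-3α,4α-diol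
Conditions: OsO4 (5 mol %), NMO, acetone/H2O, rt
Reagents that add atoms: osmium tetroxide, O=[Os](=O)(=O)=O; 4-methylmorpholine N-oxide, C[N+]1([O-])CCOCC1
Why: Upjohn dihydroxylation; the syn addition should occur on the α face of the Δ3 alkene because the axial C14 methyl blocks the β face at C4, while the Δ6 alkene is shielded by the C11 and C8 silyloxy groups, so C3 and C4 (3α-OH, 4α-OH, 4β-methyl) are set together.

Step 19
Reactants: 25 tiglic acid [(2E)-2-methylbut-2-enoic acid]
Product: 26 (2E)-2-methylbut-2-en-1-ol
Conditions: LiAlH4, Et2O, 0 °C → rt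
Reagents that add atoms: none
Why: Hydride reduction of the carboxylic acid to the primary allylic alcohol leaves the (E)-alkene unchanged.

Step 20
Reactants: 26 (2E)-2-methylbut-2-en-1-ol
Product: 27 [(2R,3R)-2,3-dimethyloxiran-2-yl]methanol
Conditions: Ti(OiPr)4 (10 mol %), D-(−)-diisopropyl tartrate (12 mol %), t-BuOOH, 4 Å MS, CH2Cl2, −20 °C; non-aqueous work-up
Reagents that add atoms: tert-butyl hydroperoxide, CC(C)(C)OO
Why: Sharpless asymmetric epoxidation; with the D-(−)-tartrate the oxygen is delivered to the face of the (E)-allylic alcohol that gives the (2R,3R)-epoxy alcohol, and the alkene geometry is carried into the epoxide.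

Step 21
Reactants: 27 [(2R,3R)-2,3-dimethyloxiran-2-yl]methanol
Product: 28 (2S,3R)-2,3-dimethyloxirane-2-carboxylic acid
Conditions: RuCl3·xH2O (2 mol %), NaIO4, MeCN/CCl4/H2O, rt
Reagents that add atoms: water, O
Why: RuO4 generated in situ oxidises the primary alcohol through the aldehyde hydrate to the acid without opening the epoxide; the C2 descriptor changes only through the CIP ranking.

Step 22
Reactants: 28 (2S,3R)-2,3-dimethyloxirane-2-carboxylic acid
Product: 29 (2R,3S)-3-chloro-2-hydroxy-2-methylbutanoic acid
Conditions: HCl (4 M in dioxane), 0 °C → rt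
Reagents that add atoms: hydrogen chloride, Cl
Why: Acid-promoted SN2 opening of the epoxide by chloride at C3, the only carbon open to backside attack (C2 is fully substituted and deactivated by the carboxyl group), inverts C3 and gives the (2R,3S)-chlorohydrin.

Step 23
Reactants: 29 (2R,3S)-3-chloro-2-hydroxy-2-methylbutanoic acid
Product: 31 (2R,3S)-3-chloro-2-methyl-2-(triethylsilyloxy)butanoic acid, via bis(triethylsilyl) derivative 30 (not isolated)
Conditions: TESOTf (2.3 equiv), 2,6-lutidine, CH2Cl2, 0 °C; then AcOH/THF/H2O, rt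
Reagents that add atoms: triethylsilyl trifluoromethanesulfonate, CC[Si](CC)(CC)OS(=O)(=O)C(F)(F)F
Why: Silylation of both the tertiary alcohol and the acid, then selective hydrolysis of the labile silyl ester, masks the tertiary hydroxyl that would otherwise compete during activation of the acid.

Step 24
Reactants: 24 8α-(tert-butyldimethylsilyloxy)-11-(triethylsilyloxy)eudesm-6-ene-3α,4α-diol; 31 (2R,3S)-3-chloro-2-methyl-2-(triethylsilyloxy)butanoic acid
Product: 33 8α-(tert-butyldimethylsilyloxy)-4α-hydroxy-11-(triethylsilyloxy)eudesm-6-en-3α-yl (2R,3S)-3-chloro-2-methyl-2-(triethylsilyloxy)butanoate, via acid chloride 32 (not isolated)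
Conditions: 31, Ghosez's reagent (1-chloro-N,N,2-trimethylprop-1-en-1-amine), CH2Cl2, 0 °C → rt; then 24, DMAP, Et3N, CH2Cl2, rt → 40 °C
Reagents that add atoms: none
Why: DMAP-catalysed acylation by an acid chloride made under neutral conditions; only the secondary C3 hydroxyl reacts because the C4 hydroxyl is tertiary, and the acid has no α-hydrogen, so neither ketene formation nor epimerisation is possible.

Step 25
Reactants: 33 8α-(tert-butyldimethylsilyloxy)-4α-hydroxy-11-(triethylsilyloxy)eudesm-6-en-3α-yl (2R,3S)-3-chloro-2-methyl-2-(triethylsilyloxy)butanoate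
Product: 34 4α,8α,11-trihydroxyeudesm-6-en-3α-yl (2R,3S)-3-chloro-2-hydroxy-2-methylbutanoate
Conditions: HF·pyridine, pyridine, THF, 0 °C → rt
Reagents that add atoms: none
Why: Fluoride cleavage of all three silyl ethers under buffered, weakly acidic conditions, which avoid the alkoxide that could close the chlorohydrin to an epoxide.

Step 26
Reactants: 34 4α,8α,11-trihydroxyeudesm-6-en-3α-yl (2R,3S)-3-chloro-2-hydroxy-2-methylbutanoate
Product: 35 4α,11-dihydroxy-8-oxoeudesm-6-en-3α-yl (2R,3S)-3-chloro-2-hydroxy-2-methylbutanoate (CNP0288516.1; 3R,4S,5R,10R)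
Conditions: activated MnO2, CH2Cl2, rt
Reagents that add atoms: none
Why: MnO2 oxidises only the allylic secondary alcohol at C8 to the enone; the tertiary alcohols, the ester and the alkyl chloride are inert, and no base is present that could move H-5.

**Compound list**

1 | 2-methylbut-3-yn-2-ol | CC(C)(O)C#C | starting material
2 | 2,6-dimethyl-3-methylidenehept-4-yne-2,6-diol | CC(C)(O)C(=C)C#CC(C)(C)O | intermediate
3 | 2-methyl-3-methylidenepent-4-yn-2-ol | CC(C)(O)C(=C)C#C | intermediate
4 | oxepan-2-one (ε-caprolactone) | O=C1CCCCCO1 | starting material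
5 | 6-hydroxy-N-methoxy-N-methylhexanamide | CON(C)C(=O)CCCCCO | intermediate
6 | dilithium derivative of 3 (lithium alkoxide and lithium acetylide) | [Li]OC(C)(C)C(=C)C#C[Li] | intermediate (not isolated)
7 | 1,10-dihydroxy-10-methyl-9-methylideneundec-7-yn-6-one | OCCCCCC(=O)C#CC(=C)C(C)(C)O | intermediate
8 | (6R)-10-methyl-9-methylideneundec-7-yne-1,6,10-triol | OCCCCC[C@@H](O)C#CC(=C)C(C)(C)O | intermediate
9 | (6R,7E)-10-methyl-9-methylideneundec-7-ene-1,6,10-triol | OCCCCC[C@@H](O)/C=C/C(=C)C(C)(C)O | intermediate
10 | (6R,7E)-10-methyl-9-methylidene-1,6,10-tris(triethylsilyloxy)undec-7-ene | CC[Si](CC)(CC)OCCCCC[C@@H](O[Si](CC)(CC)CC)/C=C/C(=C)C(C)(C)O[Si](CC)(CC)CC | intermediate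
11 | (6R,7E)-10-methyl-9-methylidene-6,10-bis(triethylsilyloxy)undec-7-enal | O=CCCCC[C@@H](O[Si](CC)(CC)CC)/C=C/C(=C)C(C)(C)O[Si](CC)(CC)CC | intermediate
12 | (6R,7E)-2-[(dimethylamino)methyl]-10-methyl-9-methylidene-6,10-bis(triethylsilyloxy)undec-7-enal (C2 epimers) | O=CC(CN(C)C)CCC[C@@H](O[Si](CC)(CC)CC)/C=C/C(=C)C(C)(C)O[Si](CC)(CC)CC | intermediate (not isolated)
13 | (6R,7E)-10-methyl-2,9-dimethylidene-6,10-bis(triethylsilyloxy)undec-7-enal | O=CC(=C)CCC[C@@H](O[Si](CC)(CC)CC)/C=C/C(=C)C(C)(C)O[Si](CC)(CC)CC | intermediate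
14 | (4R,5R,10S)-4α,11-bis(triethylsilyloxy)-15-noreudesm-6-en-14-al | O=C[C@]12CCC[C@@H](O[Si](CC)(CC)CC)[C@@H]1C=C(C(C)(C)O[Si](CC)(CC)CC)CC2 | intermediate
15 | 4-methylbenzenesulfonylhydrazone of 14 | Cc1ccc(cc1)S(=O)(=O)N/N=C/[C@]12CCC[C@@H](O[Si](CC)(CC)CC)[C@@H]1C=C(C(C)(C)O[Si](CC)(CC)CC)CC2 | intermediate (not isolated)
16 | 4α,11-bis(triethylsilyloxy)-15-noreudesm-6-ene | C[C@]12CCC[C@@H](O[Si](CC)(CC)CC)[C@@H]1C=C(C(C)(C)O[Si](CC)(CC)CC)CC2 | intermediate
17 | 4α,11-bis(triethylsilyloxy)-15-noreudesm-6-en-8α-ol | C[C@]12CCC[C@@H](O[Si](CC)(CC)CC)[C@@H]1C=C(C(C)(C)O[Si](CC)(CC)CC)[C@@H](O)C2 | intermediate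
18 | 8α-(tert-butyldimethylsilyloxy)-4α,11-bis(triethylsilyloxy)-15-noreudesm-6-ene | C[C@]12CCC[C@@H](O[Si](CC)(CC)CC)[C@@H]1C=C(C(C)(C)O[Si](CC)(CC)CC)[C@@H](O[Si](C)(C)C(C)(C)C)C2 | intermediate
19 | 8α-(tert-butyldimethylsilyloxy)-11-(triethylsilyloxy)-15-noreudesm-6-en-4α-ol | C[C@]12CCC[C@@H](O)[C@@H]1C=C(C(C)(C)O[Si](CC)(CC)CC)[C@@H](O[Si](C)(C)C(C)(C)C)C2 | intermediate
20 | 8α-(tert-butyldimethylsilyloxy)-11-(triethylsilyloxy)-15-noreudesm-6-en-4-one | C[C@]12CCCC(=O)[C@@H]1C=C(C(C)(C)O[Si](CC)(CC)CC)[C@@H](O[Si](C)(C)C(C)(C)C)C2 | intermediate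
21 | lithium Δ3-enolate of 20 | C[C@]12CCC=C(O[Li])[C@@H]1C=C(C(C)(C)O[Si](CC)(CC)CC)[C@@H](O[Si](C)(C)C(C)(C)C)C2 | intermediate (not isolated)
22 | 8α-(tert-butyldimethylsilyloxy)-11-(triethylsilyloxy)-15-noreudesma-3,6-dien-4-yl trifluoromethanesulfonate | C[C@]12CCC=C(OS(=O)(=O)C(F)(F)F)[C@@H]1C=C(C(C)(C)O[Si](CC)(CC)CC)[C@@H](O[Si](C)(C)C(C)(C)C)C2 | intermediate
23 | 8α-(tert-butyldimethylsilyloxy)-11-(triethylsilyloxy)eudesma-3,6-diene | C[C@]12CCC=C(C)[C@@H]1C=C(C(C)(C)O[Si](CC)(CC)CC)[C@@H](O[Si](C)(C)C(C)(C)C)C2 | intermediate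
24 | 8α-(tert-butyldimethylsilyloxy)-11-(triethylsilyloxy)eudesm-6-ene-3α,4α-diol | C[C@]12CC[C@@H](O)[C@@](C)(O)[C@@H]1C=C(C(C)(C)O[Si](CC)(CC)CC)[C@@H](O[Si](C)(C)C(C)(C)C)C2 | intermediate
25 | tiglic acid [(2E)-2-methylbut-2-enoic acid] | C/C=C(\C)C(=O)O | starting material
26 | (2E)-2-methylbut-2-en-1-ol | C/C=C(\C)CO | intermediate
27 | [(2R,3R)-2,3-dimethyloxiran-2-yl]methanol | C[C@H]1O[C@]1(C)CO | intermediate
28 | (2S,3R)-2,3-dimethyloxirane-2-carboxylic acid | C[C@H]1O[C@]1(C)C(=O)O | intermediate
29 | (2R,3S)-3-chloro-2-hydroxy-2-methylbutanoic acid | C[C@H](Cl)[C@](C)(O)C(=O)O | intermediate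
30 | triethylsilyl (2R,3S)-3-chloro-2-methyl-2-(triethylsilyloxy)butanoate | C[C@H](Cl)[C@](C)(O[Si](CC)(CC)CC)C(=O)O[Si](CC)(CC)CC | intermediate (not isolated)
31 | (2R,3S)-3-chloro-2-methyl-2-(triethylsilyloxy)butanoic acid | C[C@H](Cl)[C@](C)(O[Si](CC)(CC)CC)C(=O)O | intermediate
32 | (2S,3S)-3-chloro-2-methyl-2-(triethylsilyloxy)butanoyl chloride | C[C@H](Cl)[C@](C)(O[Si](CC)(CC)CC)C(Cl)=O | intermediate (not isolated)
33 | 8α-(tert-butyldimethylsilyloxy)-4α-hydroxy-11-(triethylsilyloxy)eudesm-6-en-3α-yl (2R,3S)-3-chloro-2-methyl-2-(triethylsilyloxy)butanoate | C[C@H](Cl)[C@](C)(O[Si](CC)(CC)CC)C(=O)O[C@@H]1CC[C@]2(C)C[C@H](O[Si](C)(C)C(C)(C)C)C(C(C)(C)O[Si](CC)(CC)CC)=C[C@H]2[C@]1(C)O | intermediate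
34 | 4α,8α,11-trihydroxyeudesm-6-en-3α-yl (2R,3S)-3-chloro-2-hydroxy-2-methylbutanoate | C[C@H](Cl)[C@](C)(O)C(=O)O[C@@H]1CC[C@]2(C)C[C@H](O)C(C(C)(C)O)=C[C@H]2[C@]1(C)O | intermediate
35 | 4α,11-dihydroxy-8-oxoeudesm-6-en-3α-yl (2R,3S)-3-chloro-2-hydroxy-2-methylbutanoate (CNP0288516.1) | C[C@H](Cl)[C@](C)(O)C(=O)O[C@@H]1CC[C@]2(C)CC(=O)C(C(C)(C)O)=C[C@H]2[C@]1(C)O | target

**Count and risks**

Total step count: 26. Longest linear sequence: 20 steps (steps 1, 2, 4–18, 24–26, from 2-methylbut-3-yn-2-ol); 19 from ε-caprolactone.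

Most likely to fail:

Step 10. The C4 silyloxy group may not discriminate the two diene faces well enough, or it may prefer the axial site. The formyl-exo (cis-fused) pathway may also compete, or the Lewis acid may ionise the allylic silyl ethers. In each case 14 would be accompanied by isomers of the wrong sense; these are separable at this stage only. The fallback moves the control from the substrate to the reagent. It sets out from 13 and cyclises it with a chiral oxazaborolidinium Lewis acid (CBS-type, triflimide-activated, CH2Cl2, −78 °C), a catalyst class established for Diels–Alder additions of 2-alkylacroleins to 2-substituted dienes. The catalyst enantiomer is chosen so that it reinforces the C4 centre, and the route is rejoined at 14. No new compound arises (none, F0).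

Step 16. Deprotonation may take H-5 instead of H-3, because H-5 is both α to the carbonyl and allylic. That would epimerise C5 or lead to sulfonylation of the conjugated dienolate. The fallback avoids enolate regiochemistry altogether with a Shapiro sequence. It sets out from 20, which is condensed with 2,4,6-triisopropylbenzenesulfonyl hydrazide (THF, rt) to the trisylhydrazone F1, with the sulfonamide nitrogen syn to the less hindered C3. Two equivalents of n-BuLi (THF/TMEDA, −78 → 0 °C) remove N–H and the syn C3 proton, and loss of sulfinate and N2 gives the alkenyllithium F2. Iodomethane then gives 23 directly, so that 22 is bypassed.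

Step 12. The ene oxidation may be slow on the hindered alkene, may over-oxidise, or may strip the C4 silyl ether under the acidic selenium conditions. The fallback reaches the same alcohol by oxygen transposition and sets out from 16. Photooxygenation (O2, tetraphenylporphyrin, hν, CH2Cl2) should take hydrogen from C8, geminal to the bulky C11 group, and give the allylic hydroperoxide F3. Ac2O/pyridine (Kornblum–DeLaMare dehydration) turns it into the enone F4. Weitz–Scheffer epoxidation (H2O2, NaOH, MeOH) from the α face gives the epoxy ketone F5. Wharton transposition (N2H4·H2O, AcOH, MeOH) then returns the C6=C7 alkene with the hydroxyl on C8α, which is 17.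

**Further compounds**

F0 | step 10 | none | none
F1 | step 16 | 2,4,6-triisopropylbenzenesulfonylhydrazone of 20 (N–N syn to C3) | C[C@]12CCC/C(=N\NS(=O)(=O)c3c(C(C)C)cc(C(C)C)cc3C(C)C)[C@@H]1C=C(C(C)(C)O[Si](CC)(CC)CC)[C@@H](O[Si](C)(C)C(C)(C)C)C2
F2 | step 16 | 8α-(tert-butyldimethylsilyloxy)-11-(triethylsilyloxy)-15-noreudesma-3,6-dien-4-yllithium | C[C@]12CCC=C([Li])[C@@H]1C=C(C(C)(C)O[Si](CC)(CC)CC)[C@@H](O[Si](C)(C)C(C)(C)C)C2
F3 | step 12 | 6α-hydroperoxy-4α,11-bis(triethylsilyloxy)-15-noreudesm-7-ene | C[C@]12CCC[C@@H](O[Si](CC)(CC)CC)[C@@H]1[C@@H](OO)C(C(C)(C)O[Si](CC)(CC)CC)=CC2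
F4 | step 12 | 4α,11-bis(triethylsilyloxy)-15-noreudesm-7-en-6-one | C[C@]12CCC[C@@H](O[Si](CC)(CC)CC)[C@@H]1C(=O)C(C(C)(C)O[Si](CC)(CC)CC)=CC2
F5 | step 12 | 7α,8α-epoxy-4α,11-bis(triethylsilyloxy)-15-noreudesman-6-one | C[C@]12CCC[C@@H](O[Si](CC)(CC)CC)[C@@H]1C(=O)[C@@]3(C(C)(C)O[Si](CC)(CC)CC)O[C@H]3C2
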